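A day is the unit here: in the south run, which is the asked flask followed so far, the ratio of isomer of the product to target, each as a fraction of the substrate charged, divided by the time of reading gives 0.224 /d, 0.238 /d and 0.233 /d at 2.08 d, 3.00 d and 5.00 d.

all flasks: substrate 14 mM
- south: coupling partner 1.2 equiv; the very flask that is asked about, followed so far
- flask: coupling partner 1.20 equiv; time 12 d

south run (percent of the substrate charged)

| time / d | isomer of the product / % | target / % | substrate / % |
|---|---|---|---|
| 0.417 | 0 | 29 | 13 |
| 0.625 | 0 | 26 | 12 |
| 0.833 | 2 | 21 | 9 |
| 1.25 | 3 | 19 | 8 |
| 2.08 | 7 | 15 | 8 |
| 3.00 | 5 | 7 | 4 |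
| 5.00 | 7 | 6 | 0 |

(each reading ± 1.5 percentage points)

- ratio of isomer of the product to target at 2.0 min
- ratio of isomer of the product to target at 3.0 h
- ratio of isomer of the product to target at 12 d
- which of isomer of the product and target there is more of at 12 d



A constant rate of rise integrates, from a ratio of zero, to a ratio equal to the time over a single characteristic time. These readings give 4.29 d for the level time, the time at which this line reaches a ratio of one. Two times then stand against each other, the level time and the asked 12 d, and their quotient is my reckoning for the end: 2.79, with the isomer ahead. The same line gives 0.0291 at 3.0 h and 3.23 × 10⁻⁴ at 2.0 min. The earliest reading of the south run comes later than 2.0 min, at 0.417 d, where the isomer reads 0% with a scatter of 1.5 percentage points beside target at 29%.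

The forecast gives 0.001 at 2.0 min, 0.03 at 3.0 h and 3.5 at 12 d, with isomer of the product ahead, and reads the rising ratio as suggesting that “the isomer arises from the target, not in parallel with it”. Its end value stands above mine.

The flask gives 0.0167 at 2.0 min, 0.0258 at 3.0 h and 3.35 at 12 d, with isomer of the product ahead.

    2 substrate → self-condensation product (k = 27.5 /M/h)
    substrate + coupling partner ⇌ isomer of the product (K = 2300 /M, k = 0.843 /M/h)
    substrate + coupling partner ⇌ target (K = 230 /M, k = 50.8 /M/h)
    coupling partner ⇌ dormant form (K = 0.520, k = 0.332 /h)

The selectivity factor, the rate constant to the isomer over that to target, is 0.0166. Isomer and target stood level at 4.93 d, against the level time of 4.29 d. That level time puts 12 d at a ratio of 2.79 where this flask reached 3.35. The same level time, applied to the neighbour charged with 3.5 mM of substrate at the same equivalents, again gives 2.79; that neighbour reached 3.30, with target at 1.44% and isomer at 4.74%.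

(The runs were computed from invented constants, and the scatter is random.)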